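**Plan**

- Cuts: the angelate (C2–O) and acetate (C4–O) esters, the exocyclic C11=C13 bond, the lactone C8–O–C12 bond, then in the carbocycle C1–C10 (retro-Cope) and C6–C7 together with the transient C6–C8 bond (retro-cyclopropanation).
- Enabling feature (ring C1, C5–C10; chain C2–C4 on C1; lactone C11, C12, methylene C13; methyls on C5 and C10): the C5=C6 alkene, the adjacent C1/C10 stereocentres, the C7 branch and the C8 oxygen sit where a cis-divinylcyclopropane C6–C7–C8 with a siloxy group on C8 leaves them after a [3,3] shift.
- Forward: a C6–C5–C1–C4 vinylcarbene precursor (five steps) and a C12–C7–C10 siloxydiene (three steps) are made separately; one flask gives the cyclopropane and then the seven-membered ring; the γ-lactone is closed next, then the methylene and the two esters follow.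
- Stereochemistry: C2 from (S)-α-hydroxy-γ-butyrolactone; C7 from the catalyst-chosen face of the Z enol ether; C1 and C10 from the E and Z alkene geometries through the boat Cope; C8 from hydride attack anti to the C7 arm; angelate geometry from angelic acid.

Key step: step 9

Assumption: one enantiomer of Rh2(PTAD)4, dirhodium tetrakis[(1-adamantyl)(N-phthalimido)acetate], is taken to select the required enol ether face; the C2 centre is remote, so the sense of induction rests with the catalyst and is to be established in a trial.

**Route**

Step 1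
Reactants: 1 (S)-α-hydroxy-γ-butyrolactone
Product: 2 (S)-2,4-dihydroxy-N-methoxy-N-methylbutanamide
Conditions: MeNH(OMe)·HCl, i-PrMgCl, THF, −20 → 0 °C; aq. NH4Cl; crude used directly
Reagents that add atoms: N,O-dimethylhydroxylamine hydrochloride, CNOC.Cl
Why: Aminolysis of the lactone by the chloromagnesium amide of N,O-dimethylhydroxylamine is a standard ring opening to the N-methoxy-N-methylamide, and C2 is untouched because the α-hydroxyl is deprotonated first and its alkoxide suppresses enolisation.

Step 2
Reactants: 2 (S)-2,4-dihydroxy-N-methoxy-N-methylbutanamide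
Product: 3 (S)-2,4-bis(tert-butyldimethylsilyloxy)-N-methoxy-N-methylbutanamide
Conditions: TBSCl, imidazole, DMF, rt
Reagents that add atoms: tert-butyldimethylsilyl chloride, CC(C)(C)[Si](C)(C)Cl
Why: Imidazole-promoted silylation protects the primary and the secondary hydroxyl in one operation and blocks re-lactonisation without affecting the stereocentre.

Step 3
Reactants: 3 (S)-2,4-bis(tert-butyldimethylsilyloxy)-N-methoxy-N-methylbutanamide
Product: 4 (S)-2,4-bis(tert-butyldimethylsilyloxy)butanal
Conditions: i-Bu2AlH, THF, −78 °C; aq. potassium sodium tartrate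
Reagents that add atoms: none
Why: Hydride addition to the N-methoxy-N-methylamide gives a chelated tetrahedral aluminium adduct that releases the aldehyde only on work-up, so over-reduction is avoided, and the epimerisable α-silyloxy aldehyde is used at once.

Step 4
Reactants: 4 (S)-2,4-bis(tert-butyldimethylsilyloxy)butanal; 5 2-(triphenylphosphoranylidene)propanal
Product: 6 (S,E)-4,6-bis(tert-butyldimethylsilyloxy)-2-methylhex-2-enal
Conditions: toluene, 80 °C
Reagents that add atoms: none
Why: Wittig olefination with the stabilised formyl ylide is E-selective and neutral, so the trisubstituted E enal should form without epimerising C2.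

Step 5
Reactants: 6 (S,E)-4,6-bis(tert-butyldimethylsilyloxy)-2-methylhex-2-enal
Product: 7 N-[2-(trifluoromethyl)phenylsulfonyl]hydrazone of enal 6
Conditions: 2-(CF3)C6H4SO2NHNH2, MeOH, rt
Reagents that add atoms: 2-(trifluoromethyl)benzenesulfonohydrazide, NNS(=O)(=O)c1ccccc1C(F)(F)F
Why: Uncatalysed condensation gives the conjugated N-sulfonylhydrazone, and the electron-poor 2-(trifluoromethyl)benzenesulfonyl group is chosen because such hydrazones release the diazo compound below room temperature.

Step 6
Reactants: 8 methyl 4-chloro-4-oxobutanoate; 9 propyne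
Product: 10 methyl 4-oxohept-5-ynoate
Conditions: PdCl2(PPh3)2 (2 mol %), CuI (4 mol %), Et3N, THF, 0 °C → rt
Reagents that add atoms: none
Why: Acyl Sonogashira coupling (oxidative addition of the acid chloride to palladium, transmetalation from the copper acetylide) gives the ynone and leaves the methyl ester untouched.

Step 7
Reactants: 10 methyl 4-oxohept-5-ynoate
Product: 11 methyl (Z)-4-(triethylsilyloxy)hept-3-en-5-ynoate
Conditions: Et3SiOTf, Et3N, CH2Cl2, −78 → 0 °C
Reagents that add atoms: triethylsilyl trifluoromethanesulfonate, CC[Si](CC)(CC)OS(=O)(=O)C(F)(F)F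
Why: Soft enolisation with silyl triflate and amine can occur only at C3, the sole enolisable position of the ketone, and should favour the Z enol ether with the ester arm cis to the siloxy group, the usual outcome for acyclic ketones under these conditions.

Step 8
Reactants: 11 methyl (Z)-4-(triethylsilyloxy)hept-3-en-5-ynoate
Product: 12 methyl (3Z,5Z)-4-(triethylsilyloxy)hepta-3,5-dienoate
Conditions: H2 (1 atm), Pd/CaCO3 poisoned with Pb(OAc)2 (Lindlar catalyst), quinoline, hexane, rt
Reagents that add atoms: none
Why: Syn addition of hydrogen on the poisoned palladium surface (Lindlar semihydrogenation) converts the alkyne into the Z propenyl group, while the trisubstituted siloxy alkene is not reduced.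

Step 9
Reactants: 7 N-sulfonylhydrazone of enal 6; 12 methyl (3Z,5Z)-4-(triethylsilyloxy)hepta-3,5-dienoate
Product: 15 siloxy cycloheptadiene ester, via vinyl diazo compound 13 (not isolated), via divinylcyclopropane 14 (not isolated)
Conditions: NaH, CH2Cl2, 0 °C; then 12 (1.5 equiv), Rh2(PTAD)4 (2 mol %, the enantiomer that gives S at C7 of 14), −40 °C → rt; then toluene, 80 °C
Reagents that add atoms: none
Why: Proposed new method: the sodium salt of 7 loses arylsulfinate below room temperature to give vinyl diazo compound 13, from which the dirhodium tetracarboxylate (divalent rhodium) forms an electrophilic vinylcarbene whose carbene carbon C6 carries only hydrogen, so that, like an acceptor-only carbene, it can add in a concerted asynchronous [2+1] step to the trisubstituted but most electron-rich alkene of 12, the C7=C8 silyl enol ether, closing the three-membered ring C6–C7–C8 of 14 by forming C6–C7 and C6–C8 with retention of the Z enol ether geometry. The closest known reaction types are the dirhodium-catalysed cyclopropanation/Cope sequence (formal 4+3) of ester-substituted vinylcarbenoids with 2-siloxydienes and vinylcarbene transfer from α,β-unsaturated N-sulfonylhydrazones to simple alkenes, whereas an acceptor-free vinylcarbene on a trisubstituted siloxydiene under catalyst control is untested. The seven-membered ring is closed in the same flask by a boat [3,3]-sigmatropic (Cope) rearrangement of the cis-divinylcyclopropane, which forms C1–C10, breaks C6–C8 and is driven by release of ring strain. The cyclopropane centres C6, C7 and C8 are set by the chiral ligand sphere, which selects the enol ether face, together with the stereospecific syn addition, C7 is carried unchanged into 15, C1 follows from the E alkene of the carbene fragment (side chain outward in the boat, hence cis to the C7 arm) and C10 from the Z propenyl group (methyl inward, hence trans to both). The step needs site selectivity (the enol ether is far more nucleophilic than the propenyl alkene), cis-divinyl geometry (the alkenyl group of the carbene prefers the cyclopropane face that holds C7–H and the propenyl group over the face crowded by the siloxy group and the ester arm) and suppression of vinylogous attack (the C1 terminus is substituted). Because the ester arm ends up trans to both alkenyl groups, only the small propenyl methyl points into the boat, so warming to 80 °C should complete the rearrangement.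

Step 10
Reactants: 15 siloxy cycloheptadiene ester
Product: 16 β,γ-unsaturated cycloheptenone ester
Conditions: Bu4NF, AcOH, THF, −78 → −30 °C
Reagents that add atoms: none
Why: Fluoride attacks the silicon of the enol ether far faster than that of the alkyl tert-butyldimethylsilyl ethers, and protonation at C9 by acetic acid at low temperature should give the β,γ-unsaturated ketone without epimerising C7 or moving the C5=C6 alkene into conjugation.

Step 11
Reactants: 16 β,γ-unsaturated cycloheptenone ester
Product: 18 cis-fused lactone bis-silyl ether, via hydroxy ester 17 (not isolated)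
Conditions: LiBH(s-Bu)3, THF, −78 °C → rt; aq. NH4Cl
Reagents that add atoms: none
Why: The bulky trialkylborohydride should attack the C8 carbonyl from the face opposite to the adjacent C7 ester arm (new centre C8 under substrate control), and the resulting alkoxide, cis to that arm, closes the γ-lactone by 5-exo-trig acyl substitution on the methyl ester as the mixture warms.

Step 12
Reactants: 18 cis-fused lactone bis-silyl ether
Product: 19 α-(dimethylaminomethyl) lactone
Conditions: LiN(i-Pr)2, THF, −78 °C; then dimethylmethyleneiminium iodide, −78 °C → rt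
Reagents that add atoms: N,N-dimethylmethyleneiminium iodide, C=[N+](C)C.[I-]
Why: The lactone enolate adds to the iminium salt at C11 (Mannich reaction), and the configuration of the new centre is irrelevant because it is removed in the next step.

Step 13
Reactants: 19 α-(dimethylaminomethyl) lactone
Product: 21 α-methylene lactone bis-silyl ether, via ammonium iodide 20 (not isolated)
Conditions: MeI, MeOH, rt; then aq. NaHCO3, CH2Cl2, rt
Reagents that add atoms: none
Why: Exhaustive N-methylation followed by base-induced β-elimination of trimethylamine (Hofmann-type elimination) gives the α-methylene lactone under conditions too mild to affect the silyl ethers or the ring alkene.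

Step 14
Reactants: 21 α-methylene lactone bis-silyl ether
Product: 22 α-methylene lactone diol
Conditions: HF·pyridine, pyridine, THF, 0 °C → rt
Reagents that add atoms: none
Why: Buffered hydrogen fluoride cleaves both tert-butyldimethylsilyl ethers while the α-methylene lactone, which would suffer conjugate addition with basic fluoride sources, stays intact.

Step 15
Reactants: 22 α-methylene lactone diol
Product: 23 primary acetate with free C2 hydroxyl
Conditions: AcCl (1.05 equiv), 2,4,6-collidine, CH2Cl2, −78 °C
Reagents that add atoms: acetyl chloride, CC(Cl)=O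
Why: At −78 °C acetyl chloride with the hindered base acylates the unhindered primary C4 hydroxyl much faster than the secondary C2 hydroxyl next to the ring, a known selective monoacylation of 1,3-diols.

Step 16
Reactants: 23 primary acetate with free C2 hydroxyl; 24 angelic acid
Product: 26 target CNP0163960.1, via mixed anhydride 25 (not isolated)
Conditions: 24, 2,4,6-Cl3C6H2COCl, Et3N, toluene, rt; then 23, toluene, 80 °C
Reagents that add atoms: none
Why: Yamaguchi esterification, in which the alcohol attacks the angeloyl carbonyl of the mixed anhydride because the aroyl carbonyl is shielded, and the absence of nucleophilic catalysts and strong base should keep the Z geometry from isomerising to the tiglate, with no stereocentre touched.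

**Compound list**

1 | (S)-3-hydroxydihydrofuran-2(3H)-one, (S)-α-hydroxy-γ-butyrolactone | O[C@H]1CCOC1=O | starting material
2 | (S)-2,4-dihydroxy-N-methoxy-N-methylbutanamide | CON(C)C(=O)[C@@H](O)CCO | intermediate
3 | (S)-2,4-bis(tert-butyldimethylsilyloxy)-N-methoxy-N-methylbutanamide | CON(C)C(=O)[C@@H](O[Si](C)(C)C(C)(C)C)CCO[Si](C)(C)C(C)(C)C | intermediate
4 | (S)-2,4-bis(tert-butyldimethylsilyloxy)butanal | O=C[C@@H](O[Si](C)(C)C(C)(C)C)CCO[Si](C)(C)C(C)(C)C | intermediate
5 | 2-(triphenylphosphoranylidene)propanal | CC(C=O)=P(c1ccccc1)(c1ccccc1)c1ccccc1 | starting material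
6 | (S,E)-4,6-bis(tert-butyldimethylsilyloxy)-2-methylhex-2-enal | O=C/C(C)=C/[C@@H](O[Si](C)(C)C(C)(C)C)CCO[Si](C)(C)C(C)(C)C | intermediate
7 | N'-[(1E,2E,4S)-4,6-bis(tert-butyldimethylsilyloxy)-2-methylhex-2-en-1-ylidene]-2-(trifluoromethyl)benzenesulfonohydrazide | FC(F)(F)c1ccccc1S(=O)(=O)N/N=C/C(C)=C/[C@@H](O[Si](C)(C)C(C)(C)C)CCO[Si](C)(C)C(C)(C)C | intermediate
8 | methyl 4-chloro-4-oxobutanoate | COC(=O)CCC(Cl)=O | starting material
9 | propyne | CC#C | starting material
10 | methyl 4-oxohept-5-ynoate | COC(=O)CCC(=O)C#CC | intermediate
11 | methyl (Z)-4-(triethylsilyloxy)hept-3-en-5-ynoate | COC(=O)C/C=C(\O[Si](CC)(CC)CC)C#CC | intermediate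
12 | methyl (3Z,5Z)-4-(triethylsilyloxy)hepta-3,5-dienoate | COC(=O)C/C=C(\O[Si](CC)(CC)CC)/C=C\C | intermediate
13 | (S,E)-4,6-bis(tert-butyldimethylsilyloxy)-1-diazo-2-methylhex-2-ene (formed in the flask, not isolated) | [N-]=[N+]=C/C(C)=C/[C@@H](O[Si](C)(C)C(C)(C)C)CCO[Si](C)(C)C(C)(C)C | intermediate
14 | methyl 2-{2-[(S,E)-4,6-bis(tert-butyldimethylsilyloxy)hex-2-en-2-yl]-3-[(Z)-prop-1-enyl]-3-(triethylsilyloxy)cyclopropyl}acetate; the two alkenyl groups cis, the acetate arm cis to the siloxy group and trans to both alkenyl groups; C6 R, C7 S in target locants (formed in the flask, not isolated) | COC(=O)C[C@H]1[C@H](/C(C)=C/[C@@H](O[Si](C)(C)C(C)(C)C)CCO[Si](C)(C)C(C)(C)C)[C@]1(O[Si](CC)(CC)CC)/C=C\C | intermediate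
15 | methyl 2-{4-[(S)-1,3-bis(tert-butyldimethylsilyloxy)propyl]-3,5-dimethyl-7-(triethylsilyloxy)cyclohepta-2,6-dien-1-yl}acetate; ring C1 (S) acetate arm and C4 (S) side chain cis, C5 methyl trans to both | COC(=O)C[C@H]1C=C(C)[C@@H]([C@H](CCO[Si](C)(C)C(C)(C)C)O[Si](C)(C)C(C)(C)C)[C@H](C)C=C1O[Si](CC)(CC)CC | intermediate
16 | methyl 2-{(1S,4S,5R)-4-[(S)-1,3-bis(tert-butyldimethylsilyloxy)propyl]-3,5-dimethyl-7-oxocyclohept-2-en-1-yl}acetate | COC(=O)C[C@H]1C=C(C)[C@@H]([C@H](CCO[Si](C)(C)C(C)(C)C)O[Si](C)(C)C(C)(C)C)[C@H](C)CC1=O | intermediate
17 | methyl 2-{(1S,4S,5R,7R)-4-[(S)-1,3-bis(tert-butyldimethylsilyloxy)propyl]-7-hydroxy-3,5-dimethylcyclohept-2-en-1-yl}acetate, hydroxyl cis to the acetate arm (formed in the flask, not isolated) | COC(=O)C[C@H]1C=C(C)[C@@H]([C@H](CCO[Si](C)(C)C(C)(C)C)O[Si](C)(C)C(C)(C)C)[C@H](C)C[C@H]1O | intermediate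
18 | (3aS,6S,7R,8aR)-6-[(S)-1,3-bis(tert-butyldimethylsilyloxy)propyl]-5,7-dimethyl-3,3a,6,7,8,8a-hexahydro-2H-cyclohepta[b]furan-2-one (cis-fused) | C1C(=O)O[C@@H]2C[C@@H](C)[C@H]([C@H](CCO[Si](C)(C)C(C)(C)C)O[Si](C)(C)C(C)(C)C)C(C)=C[C@H]12 | intermediate
19 | 3-[(dimethylamino)methyl] derivative of 18 (C3 epimers, centre removed later) | CN(C)CC1C(=O)O[C@@H]2C[C@@H](C)[C@H]([C@H](CCO[Si](C)(C)C(C)(C)C)O[Si](C)(C)C(C)(C)C)C(C)=C[C@H]12 | intermediate
20 | 3-[(trimethylammonio)methyl] lactone iodide (formed in the flask, not isolated) | C[N+](C)(C)CC1C(=O)O[C@@H]2C[C@@H](C)[C@H]([C@H](CCO[Si](C)(C)C(C)(C)C)O[Si](C)(C)C(C)(C)C)C(C)=C[C@H]12.[I-] | intermediate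
21 | (3aR,6S,7R,8aR)-6-[(S)-1,3-bis(tert-butyldimethylsilyloxy)propyl]-5,7-dimethyl-3-methylidene-3,3a,6,7,8,8a-hexahydro-2H-cyclohepta[b]furan-2-one | C=C1C(=O)O[C@@H]2C[C@@H](C)[C@H]([C@H](CCO[Si](C)(C)C(C)(C)C)O[Si](C)(C)C(C)(C)C)C(C)=C[C@H]12 | intermediate
22 | (3aR,6S,7R,8aR)-6-[(S)-1,3-dihydroxypropyl]-5,7-dimethyl-3-methylidene-3,3a,6,7,8,8a-hexahydro-2H-cyclohepta[b]furan-2-one | C=C1C(=O)O[C@@H]2C[C@@H](C)[C@H]([C@H](CCO)O)C(C)=C[C@H]12 | intermediate
23 | (S)-3-hydroxy-3-[(3aR,6S,7R,8aR)-5,7-dimethyl-3-methylidene-2-oxo-3,3a,6,7,8,8a-hexahydro-2H-cyclohepta[b]furan-6-yl]propyl acetate | C=C1C(=O)O[C@@H]2C[C@@H](C)[C@H]([C@H](CCOC(C)=O)O)C(C)=C[C@H]12 | intermediate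
24 | angelic acid, (Z)-2-methylbut-2-enoic acid | C/C=C(/C)C(=O)O | starting material
25 | (Z)-2-methylbut-2-enoic 2,4,6-trichlorobenzoic anhydride (formed in the flask, not isolated) | C/C=C(/C)C(=O)OC(=O)c1c(Cl)cc(Cl)cc1Cl | intermediate
26 | CNP0163960.1, (S)-3-acetoxy-1-[(3aR,6S,7R,8aR)-5,7-dimethyl-3-methylidene-2-oxo-3,3a,6,7,8,8a-hexahydro-2H-cyclohepta[b]furan-6-yl]propyl (Z)-2-methylbut-2-enoate | C=C1C(=O)O[C@@H]2C[C@@H](C)[C@H]([C@H](CCOC(C)=O)OC(=O)/C(C)=C\C)C(C)=C[C@H]12 | target

**Step count and risks**

Total step count: 16. Longest linear sequence: 13 steps (1 to 26 through steps 1–5 and 9–16); the diene branch (steps 6–8) joins at step 9.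

Most likely to fail:

1. Step 9 (proposed new method). The vinyl diazo intermediate may close to a pyrazole before the catalyst captures it. The carbene may add to the propenyl alkene, to both enol ether faces or trans to the propenyl group. The Cope shift may stall because of the inward methyl. The fallback uses known chemistry, leaves from aldehyde 4 and diene 12, and returns at cycloheptadiene 15. Addition of ethynylmagnesium bromide to 4 (THF, −78 °C) gives (4S)-4,6-bis(tert-butyldimethylsilyloxy)hex-1-yn-3-ol F1 (both C3 epimers, since this centre is lost later). Acylation with pivaloyl chloride (pyridine, catalytic DMAP) gives the propargylic pivalate F2. With DTBM-SEGPHOS(AuCl)2 (as the single enantiomer giving S at C7 of F3) and AgSbF6 (monovalent gold, MeNO2, rt), the known 1,2-acyloxy shift of such esters generates a pivaloyloxy-substituted vinylcarbenoid without any diazo compound. Its cis-selective, ligand-controlled cyclopropanation of the enol ether of 12 and the Cope rearrangement on warming in toluene should give the enol pivalate cycloheptadiene F3. F3 differs from 15 only by OPiv in place of methyl at C5. The Z enol ester normally formed keeps the side chain outward in the boat, as in the main route. Iron-catalysed cross-coupling of the enol pivalate with MeMgBr (FeCl2, SIMes·HCl, THF, 0 °C, slow addition so that the methyl ester survives) then gives 15.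

2. Step 11. The hydride may approach from the face of the C7 arm, because the C10 methyl sits on the intended face, or the β,γ-enone may slip into conjugation under the basic conditions. The fallback sets C8 by substitution instead of by hydride face selection; it leaves from ketone 16 and returns at lactone 18. Reduction with NaBH4/CeCl3 (MeOH, −78 °C, small non-basic hydride) is run towards the C8-epimeric hydroxy ester F4 (hydroxyl trans to the C7 arm). Saponification with LiOH (THF/H2O) gives the hydroxy acid F5. Mitsunobu lactonisation (PPh3, diisopropyl azodicarboxylate, toluene, 0 °C) closes the γ-lactone with inversion at C8 and gives 18.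

3. Step 7. Enolisation may give the E enol ether (ester arm cis to the alkynyl group), which would invert C7 relative to C1 and C10 in step 9; the enyne may also be over-reduced or isomerised in step 8. The fallback takes both alkene geometries from other sources; it leaves from acid chloride 8 and returns at diene 12. Stille acylation of 8 with (Z)-tributyl(prop-1-enyl)stannane (Pd(PPh3)4, zerovalent palladium, THF, 50 °C) gives methyl (Z)-4-oxohept-5-enoate F6 with retention of the alkene geometry. Kinetic deprotonation at C3 with LiN(SiMe3)2 in THF/DMPU at −78 °C in the presence of Et3SiCl, conditions that favour the Z(O) enolate, gives 12.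

**Further compounds**

F1 | step 9 | (4S)-4,6-bis(tert-butyldimethylsilyloxy)hex-1-yn-3-ol (both C3 epimers) | C#CC(O)[C@@H](O[Si](C)(C)C(C)(C)C)CCO[Si](C)(C)C(C)(C)C
F2 | step 9 | (4S)-4,6-bis(tert-butyldimethylsilyloxy)hex-1-yn-3-yl pivalate (both C3 epimers) | C#CC(OC(=O)C(C)(C)C)[C@@H](O[Si](C)(C)C(C)(C)C)CCO[Si](C)(C)C(C)(C)C
F3 | step 9 | enol pivalate analogue of 15, pivaloyloxy in place of the C5 methyl, same configuration | COC(=O)C[C@H]1C=C(OC(=O)C(C)(C)C)[C@@H]([C@H](CCO[Si](C)(C)C(C)(C)C)O[Si](C)(C)C(C)(C)C)[C@H](C)C=C1O[Si](CC)(CC)CC
F4 | step 11 | C8 epimer of hydroxy ester 17, hydroxyl trans to the acetate arm | COC(=O)C[C@H]1C=C(C)[C@@H]([C@H](CCO[Si](C)(C)C(C)(C)C)O[Si](C)(C)C(C)(C)C)[C@H](C)C[C@@H]1O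
F5 | step 11 | hydroxy acid from F4 | OC(=O)C[C@H]1C=C(C)[C@@H]([C@H](CCO[Si](C)(C)C(C)(C)C)O[Si](C)(C)C(C)(C)C)[C@H](C)C[C@@H]1O
F6 | step 7 | methyl (Z)-4-oxohept-5-enoate | COC(=O)CCC(=O)/C=C\C
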